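At early times the readings of the fraction of starting material left fall close to a plain exponential, a pseudo-first-order decay, and its time constant is what we carry from flask to flask.

| setting | green | amber | grey | flask |
|---|---|---|---|---|
| starting material | 0.030 M | 0.030 M | 0.015 M | 0.030 M |
| gas | 12 mM (held) | 12 mM (held) | 12 mM (held) | 12 mM (held) |
| initiator | 0.30 mM | 0.45 mM | 0.60 mM | 0.60 mM |
| remark | run made earlier | run made earlier | run made earlier |  |
| time |  |  |  | 10 h |

- green (time / h: target / %, starting material / %): 0.250: 13.3, 83.3; 0.500: 17.2, 66.3; 1.00: 22.0, 45.3; 2.00: 20.2, 26.8; 4.00: 19.7, 10.9; 8.00: 20.8, 5.1
- amber (time / h: target / %, starting material / %): 0.250: 16.9, 78.7; 0.500: 22.5, 61.2; 1.00: 23.6, 41.2; 2.00: 23.2, 19.9; 4.00: 22.5, 6.6; 8.00: 22.9, 3.2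
- grey (time / h: target / %, starting material / %): 0.250: 19.4, 75.2; 0.500: 27.7, 55.2; 1.33: 30.4, 23.8; 3.00: 27.9, 9.1; 8.00: 28.3, 0.1

(each reading ± 1 percentage point)

- time up to 10 h at which target stands highest
- the amount of target, in percent of the starting material charged, at that time

- percent here means starting material units held: one ended chains B or side product counts as two
- at the start none of coupling partner is dissolved
- the numbers in the tables scatter by 1 percentage point (one standard deviation)
- reactions considered so far: initiator -> 2 initiating radical; gas <-> coupling partner; coupling partner + first chain carrier <-> target + second chain carrier; 2 second chain carrier -> ended chains A; 2 first chain carrier -> ended chains B; target <-> isomer of the product; starting material + initiating radical -> capped initiator + first chain carrier; starting material + second chain carrier -> by-product + first chain carrier; starting material + target -> side product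

Amber and green share their starting material and differ in initiator. At 0.500 h, the logarithm of amber's fraction left is 1.19 times green's, and the square root of the initiator ratio is 1.22. So, with the starting material held, we take the decay to quicken with that root. Scaling amber's reading at 0.500 h in this way gives the flask a chain clock of 0.882 h, the time in which the fraction of starting material left falls by a factor e.

Two extreme flasks can be solved in the head. If target has no loss, its fraction follows the charge minus what is left, and it climbs with no peak. If target goes far faster than it comes, it tracks its making rate and peaks almost at once. Between them we take loss as quick as making, and that two-step series, integrated in closed form, peaks at the clock. Amber's highest target reading stands at 1.00 h, against amber's own clock of 1.02 h. So we put the flask's best near 0.882 h. For the height we expect a value between amber's peak reading of 23.6 % and grey's of 30.4 %, since amber shares the flask's starting material and grey its initiator.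

The forecast gives 26 % at 0.7 h, earlier than our clock, holding that “More initiator speeds consumption and raises the yield”.

The flask gives 26.4 % at 0.933 h.

    initiator → 2 initiating radical (k = 2.20 × 10⁻⁴ s⁻¹)
    gas ⇌ coupling partner, rate k2*(csat - [coupling partner]) (kL = 0.0520 s⁻¹)
    coupling partner + first chain carrier ⇌ target + second chain carrier (K = 1.40, k = 24000 M⁻¹ s⁻¹)
    2 second chain carrier → ended chains A (k = 3.00 × 10⁷ M⁻¹ s⁻¹)
    2 first chain carrier → ended chains B (k = 9.00 × 10⁶ M⁻¹ s⁻¹)
    target ⇌ isomer of the product (K = 1.80, k = 4.80 × 10⁻⁴ s⁻¹)
    starting material + initiating radical → capped initiator + first chain carrier (k = 1.10 × 10⁵ M⁻¹ s⁻¹)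
    starting material + second chain carrier → by-product + first chain carrier (k = 5000 M⁻¹ s⁻¹)
    starting material + target → side product (k = 0.00600 M⁻¹ s⁻¹)

At that time isomer of the product already stands at 23.6 % and side product at 13.9 %. The clock puts the starting material left at 34.7 %, and the flask holds 35.8 %.

For the neighbour with 1.5 × 10⁻⁴ M of initiator, the clock becomes 1.76 h, so on the same time course the logarithm of the fraction left is half the flask's, and the flask's final 1.0 % turns into 10.1 %. The neighbour ends with 8.60 % left, and its best target is 16.9 %.

(The data come from a simulation for an exercise, noise included.)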